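## Analysis of the target

The target is a furofuran lignan, a cis-fused 3,7-dioxabicyclo[3.3.0]octane. It is numbered here so that C2 carries the 4-hydroxy-3,5-dimethoxyphenyl group and C6 the 3,4,5-trimethoxyphenyl group; ring A is C1–C2–O3–C4–C5 and ring B is C5–C6–O7–C8–C1. These atom labels are kept for every intermediate. There are four contiguous stereocentres, (1S,2R,5S,6R): the bridgeheads C1 and C5 are cis, and each aryl group is exo, that is trans to the methylene of the other ring on the neighbouring bridgehead (C2 aryl trans to C8, C6 aryl trans to C4). But for one O-methyl group the molecule would be C2-symmetric, so the two halves are stereochemically alike yet have to be brought in one at a time. C2 and C6 are benzylic ether carbons of electron-rich arenes and lose their configuration by ionization under acid; the free para-phenol makes C2 the more fragile of the two and rules out oxidants and hydrogenolysis late in the route. The difficulty is to fix four centres in the absolute sense on a compact skeleton in which two of them are configurationally labile. The strategy rests on the position of C6: it is benzylic, bound to O7 and joined to C5 through the chain C1–C8–O7, so the C5–C6 bond can be made by inserting a carbene centre at C5 into a C–H bond of a benzyl ether that hangs from C8. C5 becomes such a centre most easily when C4 is a lactone carbonyl.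

## Retrosynthetic reasoning

**20 ⇒ 19.** The phenol is unmasked last. In 19 it is a 4-methylbenzenesulfonate rather than a silyl ether. The sulfonyloxy group makes the C2 aryl electron-poor, so the C2–O3 bond cannot ionize in any of the acid steps before it. It is removed by electron transfer, which touches neither benzylic ether.

**19 ⇒ 18.** Only C6 is changed. A carbene insertion that closes ring B is expected to place the C6 aryl on the concave face, cis to C4, so the exo centre of 19 is traced back to its C6 epimer 18. Forward, acid must open C6–O7 to the benzylic cation and let it reclose. This is done on ether 18 and not on lactone 16: in 16 the cation would sit beside the carbon α to the carbonyl, ionization would be harder, and loss of the C5 proton to an arylidene lactone would compete. The sulfonate confines the process to C6.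

**18 ⇒ 17 ⇒ 16.** C4 is taken back from methylene to a lactone carbonyl. This puts C5 α to a carbonyl, which is what a diazo group and a stabilized carbene centre need. Forward, 16 is reduced to lactol 17 and the lactol is deoxygenated through its oxocarbenium ion; no stereocentre is involved.

**16 ⇒ 15.** The C5–C6 bond is cut. This one scission removes ring B, two stereocentres and the whole second aryl arm, and leaves a monocyclic lactone whose C8 side chain is a plain benzyl ether. Cutting C6–O7 or C2–O3 instead would leave open-chain benzylic carbinols that lose their configuration on closure. Forward, the carbene centre at C5 of 15 must insert into the benzylic C–H bond; the tether length fixes the site and the C1 centre fixes the ring fusion.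

**15 ⇒ 12.** The diazo group at C5 is traced to the α-methylene of lactone 12. Forward, a plain lactone must first be activated by C-acylation before diazo transfer.

**12 ⇒ 9 + 11.** The O7–C6 bond (C6 still a methylene) is cut between primary alcohol 9 and the benzyl fragment, used as imidate 11 made from alcohol 10. The second aryl thus enters only after C1 and C2 are set. Forward, the alkylation must run under acid, because an alkoxide of 9 would shift the lactone onto the primary oxygen.

**9 ⇒ 8.** C8 is taken back to the carboxyl level, as the imide carbonyl of 8. Forward, the exocyclic imide carbonyl must be reduced in the presence of the lactone; this also releases auxiliary 3.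

**8 ⇒ 5 + 2.** The C1–C2 bond and the O3–C4 bond are cut. The aldol between succinyl imide 5 and aldehyde 2 makes C1–C2 and sets both centres at once. With the R auxiliary the syn adduct has the configuration needed at C1 and C2, and syn maps onto the trans lactone, hence onto the exo aryl at C2. The carbinol then closes on the ester.

**5 ⇒ 3 + 4 and 2 ⇒ 1.** Imide 5 comes from acylation of 3 with 4; aldehyde 2 from sulfonylation of 1.

## Alternatives that were turned down

**Alternative 1:** C5–C6 and C1–C2 are cut together, and C8, C1, C5 and C4 come from the chiral butenolide A2 (lactone carbonyl = C8, acetal carbon = C4). Forward, the 2-lithio derivative of dithiane A3 adds to C5 of A2 on the face away from the menthyloxy group, and the enolate is trapped at C1 by aldehyde A4, again anti, to give adduct A1.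
- For: three components and two C–C bonds are joined in one flask, and C1 and C5 are fixed by a cheap auxiliary. The trans relation on the butenolide translates into the cis ring fusion. The later ring closures at C2 and C6 run through benzylic cations and drift toward exo aryl groups, so there is no C6 problem; on this point it is stronger than the chosen route.
- Against: the carbinol centre C2 formed in the trapping is not reliably controlled. After A1 the dithiane must be hydrolysed beside electron-rich arenes, the C6 ketone, the lactone and the acetal reduced, and two rings closed by ionizing both benzylic carbons, so C2 and C6 end under thermodynamic control only. A methoxymethyl ether must finally be removed with acid from a p-hydroxybenzyl ether. The sequence after the key step is about twice as long.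
- Comparison: the chosen route offers instead an auxiliary-controlled C2, a catalytic ring closure and fewer operations after the key step.

**Alternative 2:** Both lactone C–O bonds (O3–C4, O7–C8) and both carbinol C–H bonds are cut, back to diketo diester A6. Forward, RuCl(p-cymene)(TsDPEN) (divalent ruthenium, in the enantiomer that delivers R carbinols) with formic acid and triethylamine reduces both aryl ketones while C1 and C5 equilibrate through their enols; each carbinol closes on the ester across C1–C5 to give dilactone A5.
- For: it is the shortest plan on paper, it is catalytic, and all four centres arise in one operation that uses the latent symmetry.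
- Against: A6 is unsymmetrical and would come from cross-coupling two different β-keto ester enolates, which gives statistical and meso/dl mixtures. Two adjacent stereolabile centres must be steered at once, and the second reduction is matched or mismatched to the first lactone. Trialkoxyaryl ketones are slow hydride acceptors. A5 then needs two lactone-to-ether reductions, each with the hazards of steps 9 and 10, and an acidic deprotection.
- Comparison: if the double dynamic reduction worked it would beat the chosen route by several steps. It stacks four selectivity demands on one untested event, whereas the chosen route spreads them over an aldol of known sense and one insertion.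

**Alternative 3:** C1–C5 and C2–O3 are cut; both rings arise in a cascade from epoxy cinnamyl ether A8. Forward, Cp2TiCl (trivalent titanium) opens the epoxide to the C5 radical, 5-exo addition to the styrene makes C1–C5 and ring B, and the benzylic C2 radical is oxidized with iodine and captured by the C4 alkoxide to give A7.
- For: A8 is a few steps from simple pieces, both rings and three stereocentres form in one operation, and only a desilylation follows. The closures tend to place aryl groups exo. On step count and on C6 it is stronger than the chosen route.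
- Against: all absolute information must come from the single benzylic centre C6 of A8. That centre demands an enantiopure aryl oxiranyl carbinol, typically by a resolution that discards half the material. It must then control C5 and C1 in a radical cyclization of only moderate bias, and C2 in a cationic closure beside a 4-silyloxyaryl group, where a quinone-methide-like cation gives little facial control. Titanium is stoichiometric, and reduction or elimination of the benzylic radical competes.
- Comparison: the chosen route is longer but sets C1 and C2 by a reagent-controlled aldol and leaves only C6 to thermodynamic control.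

Key step: step 8

Remark on the chemistry: the insertion is taken to place the C6 aryl on the concave face (cis to C4), the usual kinetic outcome of such closures; steps 9 to 12 are written for that case.

## Steps

Step 1
Reactants: 1 syringaldehyde
Product: 2 4-formyl-2,6-dimethoxyphenyl 4-methylbenzenesulfonate
Conditions: TsCl, Et3N, DMAP (cat.), CH2Cl2, 0 °C to rt
Reagents that add atoms: 4-methylbenzenesulfonyl chloride, Cc1ccc(cc1)S(Cl)(=O)=O
Why: Sulfonylation of the acidic, hindered phenol under nucleophilic catalysis. The sulfonate is kept to the last step because it makes the C2 aryl electron-poor and so protects the C2–O3 bond in every acid step.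

Step 2
Reactants: 3 (R)-4-benzyl-2-oxazolidinone; 4 methyl 4-chloro-4-oxobutanoate
Product: 5 methyl 4-[(4R)-4-benzyl-2-oxo-1,3-oxazolidin-3-yl]-4-oxobutanoate
Conditions: n-BuLi, THF, −78 °C; then 4, −78 to 0 °C
Reagents that add atoms: none
Why: N-Acylation of the lithiated oxazolidinone by the acid chloride; the methyl ester is untouched at low temperature.

Step 3
Reactants: 5 methyl 4-[(4R)-4-benzyl-2-oxo-1,3-oxazolidin-3-yl]-4-oxobutanoate; 2 4-formyl-2,6-dimethoxyphenyl 4-methylbenzenesulfonate
Product: 8 4-[(2R,3R)-3-{[(4R)-4-benzyl-2-oxo-1,3-oxazolidin-3-yl]carbonyl}-5-oxooxolan-2-yl]-2,6-dimethoxyphenyl 4-methylbenzenesulfonate (trans lactone imide), via dibutylboron Z-enolate 6 (not isolated), via syn aldol adduct 7 (not isolated)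
Conditions: Bu2BOTf, Et3N, CH2Cl2, −78 to 0 °C; 2, −78 to 0 °C; H2O2, pH 7 buffer, MeOH, 0 °C; then PPTS (cat.), PhMe, 50 °C
Reagents that add atoms: none
Why: Evans syn aldol: the Z-boron enolate of the imide reacts through a Zimmerman–Traxler chair on the face opposite the benzyl group of the R auxiliary, which sets C1 (S in target numbering) and C2 (R). The γ-hydroxy ester then lactonizes (O3–C4); the syn adduct gives the trans lactone, that is the exo aryl at C2.

Step 4
Reactants: 8 trans lactone imide
Product: 9 4-[(2R,3S)-3-(hydroxymethyl)-5-oxooxolan-2-yl]-2,6-dimethoxyphenyl 4-methylbenzenesulfonate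
Conditions: NaBH4, THF/H2O (4:1), 0 °C to rt
Reagents that add atoms: none
Why: Borohydride reduces the activated exocyclic imide carbonyl (C8) far faster than the γ-lactone and releases the auxiliary for recovery. No enolate is formed, so C1 is not epimerized.

Step 5
Reactants: 10 3,4,5-trimethoxybenzyl alcohol
Product: 11 3,4,5-trimethoxybenzyl 2,2,2-trichloroacetimidate
Conditions: Cl3CCN, DBU (cat.), CH2Cl2, 0 °C
Reagents that add atoms: trichloroacetonitrile, ClC(Cl)(Cl)C#N
Why: Base-catalysed addition of the alcohol to the nitrile, the standard preparation of benzylic trichloroacetimidates.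

Step 6
Reactants: 9 hydroxymethyl lactone; 11 3,4,5-trimethoxybenzyl 2,2,2-trichloroacetimidate
Product: 12 4-[(2R,3S)-5-oxo-3-{[(3,4,5-trimethoxybenzyl)oxy]methyl}oxolan-2-yl]-2,6-dimethoxyphenyl 4-methylbenzenesulfonate
Conditions: Me3SiOTf (5 mol %), CH2Cl2, −20 to 0 °C
Reagents that add atoms: none
Why: Acid-catalysed O-alkylation by the imidate through the stabilized trimethoxybenzyl cation forms O7–C6. No alkoxide is formed, so the lactone cannot migrate to the primary oxygen, and the electron-poor C2 aryl keeps the benzylic lactone C–O bond intact.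

Step 7
Reactants: 12 benzyl ether lactone
Product: 15 4-[(2R,3S)-4-diazo-5-oxo-3-{[(3,4,5-trimethoxybenzyl)oxy]methyl}oxolan-2-yl]-2,6-dimethoxyphenyl 4-methylbenzenesulfonate, via lithium enolate 13 (not isolated), via trifluoroacetyl lactone 14 (not isolated)
Conditions: LiN(SiMe3)2, THF, −78 °C; CF3CO2CH2CF3, −78 °C; then MsN3, Et3N, H2O, MeCN, rt
Reagents that add atoms: methanesulfonyl azide, CS(=O)(=O)N=[N+]=[N-]; 2,2,2-trifluoroethyl trifluoroacetate, FC(F)(F)C(=O)OCC(F)(F)F (adds the trifluoroacetyl group of intermediate 14 only)
Why: Detrifluoroacetylative diazo transfer: the lactone enolate is C-acylated at C5, and the resulting 1,3-dicarbonyl accepts the diazo group from the sulfonyl azide with loss of the trifluoroacetyl group as the N-acylsulfonamide. C5 is the only enolizable position and there is no leaving group on C1, so nothing eliminates.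

Step 8
Reactants: 15 diazo lactone
Product: 16 4-[(1S,2R,5R,6S)-4-oxo-6-(3,4,5-trimethoxyphenyl)-3,7-dioxabicyclo[3.3.0]octan-2-yl]-2,6-dimethoxyphenyl 4-methylbenzenesulfonate (C6 aryl endo)
Conditions: Rh2(OAc)4 (2 mol %), CH2Cl2, 40 °C, slow addition of 15
Reagents that add atoms: none
Why: Rh2(OAc)4 (divalent rhodium) attacks the diazo carbon C5, dinitrogen leaves and an electrophilic rhodium carbenoid forms at C5. Its vacant orbital engages one benzylic C6–H bond of the ether in a three-centre, hydride-transfer-like transition state that forms C5–C6 and C5–H together and frees the catalyst; this is the known intramolecular C–H insertion of α-diazo lactone carbenoids into benzylic ether C–H bonds. Ring B closes as a 1,5-insertion through the five-atom array C5–C1–C8–O7–C6. At C5 the tether on C1 can reach the carbenoid only from the face of C8, so the fusion is cis and C5 is dictated by C1. At C6 the reacting hydrogen is the one whose transition state keeps the aryl away from the carboxylate wall of the departing dirhodium unit, which puts the aryl on the concave face, cis to C4; this is the usual cis preference of such closures and is corrected in step 11. The site is secured because C6–H is the only C–H bond that is five atoms out and activated by an oxygen lone pair and an electron-rich arene; other insertions would give three- or four-membered rings. The competing path is a 1,2-hydride shift from C1 to the carbenoid carbon, which slow addition and the activation of C6–H are meant to outrun.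

Step 9
Reactants: 16 C6-endo lactone
Product: 17 4-[(1S,2R,5R,6S)-4-hydroxy-6-(3,4,5-trimethoxyphenyl)-3,7-dioxabicyclo[3.3.0]octan-2-yl]-2,6-dimethoxyphenyl 4-methylbenzenesulfonate (lactol; both C4 epimers)
Conditions: i-Bu2AlH, CH2Cl2, −78 °C; aq. potassium sodium tartrate
Reagents that add atoms: none
Why: Partial reduction of the lactone stops at the tetrahedral aluminium hemiacetal at low temperature; the aryl sulfonate and the ethers are inert.

Step 10
Reactants: 17 lactol
Product: 18 4-[(1S,2R,5S,6S)-6-(3,4,5-trimethoxyphenyl)-3,7-dioxabicyclo[3.3.0]octan-2-yl]-2,6-dimethoxyphenyl 4-methylbenzenesulfonate (C6 aryl endo)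
Conditions: Et3SiH, BF3·OEt2, CH2Cl2, −78 to −40 °C
Reagents that add atoms: none
Why: Ionic reduction: the Lewis acid ionizes the lactol to the C4 oxocarbenium ion, which takes hydride from the silane. At low temperature the benzylic ethers C2–O3 (deactivated aryl) and C6–O7 ionize far more slowly and stay closed; no stereocentre changes.

Step 11
Reactants: 18 C6-endo furofuran
Product: 19 4-[(1S,2R,5S,6R)-6-(3,4,5-trimethoxyphenyl)-3,7-dioxabicyclo[3.3.0]octan-2-yl]-2,6-dimethoxyphenyl 4-methylbenzenesulfonate (both aryls exo)
Conditions: BF3·OEt2 (0.2 equiv), CH2Cl2 (dilute), 0 °C to rt, to equilibrium; chromatography, recovered 18 resubmitted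
Reagents that add atoms: none
Why: Acid-mediated epimerization of a benzylic carbon, a known behaviour of furofuran lignans: reversible heterolysis of C6–O7 gives the trimethoxybenzyl cation, which recloses from either face, so C6 moves toward the exo aryl (trans to C4) while C1 and C5 are untouched. C2 does not ionize because its aryl bears the sulfonyloxy group. Only a modest preference for exo is expected, hence the recycling of 18.

Step 12
Reactants: 19 exo,exo furofuran sulfonate
Product: 20 4-[(1S,2R,5S,6R)-6-(3,4,5-trimethoxyphenyl)-3,7-dioxabicyclo[3.3.0]octan-2-yl]-2,6-dimethoxyphenol (target)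
Conditions: Mg, MeOH, rt; aq. NH4Cl
Reagents that add atoms: none
Why: Reductive desulfonylation: electron transfer from magnesium into the tolylsulfonyl group breaks the S–O bond and frees the phenoxide. It does not depend on access to sulfur between the two methoxy groups, and it avoids the acid and hot base that would endanger the p-hydroxybenzyl ether at C2.

## Compound list

1 | syringaldehyde | COc1cc(C=O)cc(OC)c1O | starting material
2 | 4-formyl-2,6-dimethoxyphenyl 4-methylbenzenesulfonate | COc1cc(C=O)cc(OC)c1OS(=O)(=O)c1ccc(C)cc1 | intermediate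
3 | (R)-4-benzyl-2-oxazolidinone | O=C1OC[C@@H](Cc2ccccc2)N1 | starting material
4 | methyl 4-chloro-4-oxobutanoate | COC(=O)CCC(Cl)=O | starting material
5 | methyl 4-[(4R)-4-benzyl-2-oxo-1,3-oxazolidin-3-yl]-4-oxobutanoate | COC(=O)CCC(=O)N1C(=O)OC[C@H]1Cc1ccccc1 | intermediate
6 | (Z)-dibutylboron enolate of 5 | COC(=O)C/C=C(\OB(CCCC)CCCC)N1C(=O)OC[C@H]1Cc1ccccc1 | intermediate (not isolated)
7 | methyl (3R,4R)-3-{[(4R)-4-benzyl-2-oxo-1,3-oxazolidin-3-yl]carbonyl}-4-hydroxy-4-[3,5-dimethoxy-4-(tosyloxy)phenyl]butanoate (syn aldol adduct) | O=C(N1C(=O)OC[C@H]1Cc1ccccc1)[C@H](CC(=O)OC)[C@@H](O)c1cc(OC)c(OS(=O)(=O)c2ccc(C)cc2)c(OC)c1 | intermediate (not isolated)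
8 | 4-[(2R,3R)-3-{[(4R)-4-benzyl-2-oxo-1,3-oxazolidin-3-yl]carbonyl}-5-oxooxolan-2-yl]-2,6-dimethoxyphenyl 4-methylbenzenesulfonate | O=C(N1C(=O)OC[C@H]1Cc1ccccc1)[C@@H]1CC(=O)O[C@H]1c1cc(OC)c(OS(=O)(=O)c2ccc(C)cc2)c(OC)c1 | intermediate
9 | 4-[(2R,3S)-3-(hydroxymethyl)-5-oxooxolan-2-yl]-2,6-dimethoxyphenyl 4-methylbenzenesulfonate | OC[C@@H]1CC(=O)O[C@H]1c1cc(OC)c(OS(=O)(=O)c2ccc(C)cc2)c(OC)c1 | intermediate
10 | 3,4,5-trimethoxybenzyl alcohol | COc1cc(CO)cc(OC)c1OC | starting material
11 | 3,4,5-trimethoxybenzyl 2,2,2-trichloroacetimidate | COc1cc(COC(=N)C(Cl)(Cl)Cl)cc(OC)c1OC | intermediate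
12 | 4-[(2R,3S)-5-oxo-3-{[(3,4,5-trimethoxybenzyl)oxy]methyl}oxolan-2-yl]-2,6-dimethoxyphenyl 4-methylbenzenesulfonate | COc1cc(COC[C@@H]2CC(=O)O[C@H]2c2cc(OC)c(OS(=O)(=O)c3ccc(C)cc3)c(OC)c2)cc(OC)c1OC | intermediate
13 | lithium enolate of 12 (enolate carbon = C5) | COc1cc(COC[C@@H]2C=C(O[Li])O[C@H]2c2cc(OC)c(OS(=O)(=O)c3ccc(C)cc3)c(OC)c2)cc(OC)c1OC | intermediate (not isolated)
14 | C5-trifluoroacetyl derivative of 12 (C5 unassigned) | COc1cc(COC[C@@H]2C(C(=O)C(F)(F)F)C(=O)O[C@H]2c2cc(OC)c(OS(=O)(=O)c3ccc(C)cc3)c(OC)c2)cc(OC)c1OC | intermediate (not isolated)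
15 | 4-[(2R,3S)-4-diazo-5-oxo-3-{[(3,4,5-trimethoxybenzyl)oxy]methyl}oxolan-2-yl]-2,6-dimethoxyphenyl 4-methylbenzenesulfonate | COc1cc(COC[C@@H]2C(=[N+]=[N-])C(=O)O[C@H]2c2cc(OC)c(OS(=O)(=O)c3ccc(C)cc3)c(OC)c2)cc(OC)c1OC | intermediate
16 | 4-[(1S,2R,5R,6S)-4-oxo-6-(3,4,5-trimethoxyphenyl)-3,7-dioxabicyclo[3.3.0]octan-2-yl]-2,6-dimethoxyphenyl 4-methylbenzenesulfonate | COc1cc([C@@H]2OC(=O)[C@@H]3[C@H]2CO[C@@H]3c2cc(OC)c(OC)c(OC)c2)cc(OC)c1OS(=O)(=O)c1ccc(C)cc1 | intermediate
17 | 4-[(1S,2R,5R,6S)-4-hydroxy-6-(3,4,5-trimethoxyphenyl)-3,7-dioxabicyclo[3.3.0]octan-2-yl]-2,6-dimethoxyphenyl 4-methylbenzenesulfonate (C4 epimers) | COc1cc([C@@H]2OC(O)[C@@H]3[C@H]2CO[C@@H]3c2cc(OC)c(OC)c(OC)c2)cc(OC)c1OS(=O)(=O)c1ccc(C)cc1 | intermediate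
18 | 4-[(1S,2R,5S,6S)-6-(3,4,5-trimethoxyphenyl)-3,7-dioxabicyclo[3.3.0]octan-2-yl]-2,6-dimethoxyphenyl 4-methylbenzenesulfonate | COc1cc([C@@H]2OC[C@@H]3[C@H]2CO[C@@H]3c2cc(OC)c(OC)c(OC)c2)cc(OC)c1OS(=O)(=O)c1ccc(C)cc1 | intermediate
19 | 4-[(1S,2R,5S,6R)-6-(3,4,5-trimethoxyphenyl)-3,7-dioxabicyclo[3.3.0]octan-2-yl]-2,6-dimethoxyphenyl 4-methylbenzenesulfonate | COc1cc([C@@H]2OC[C@@H]3[C@H]2CO[C@H]3c2cc(OC)c(OC)c(OC)c2)cc(OC)c1OS(=O)(=O)c1ccc(C)cc1 | intermediate
20 | 4-[(1S,2R,5S,6R)-6-(3,4,5-trimethoxyphenyl)-3,7-dioxabicyclo[3.3.0]octan-2-yl]-2,6-dimethoxyphenol | COc1cc([C@@H]2OC[C@@H]3[C@H]2CO[C@H]3c2cc(OC)c(OC)c(OC)c2)cc(OC)c1O | target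

## Step count and least certain steps

Total step count: 12. Longest linear sequence: 10 steps (steps 1, 3, 4, 6, 7, 8, 9, 10, 11, 12; the branch through step 2 is equally long).

**Step 8 (key step).** The likeliest failure is diversion of the carbenoid before it reaches C6–H: a 1,2-hydride shift from C1 that ends in a butenolide, or attack on an arene. Incomplete facial discrimination at C6 would do no harm, since that centre is equilibrated in step 11. The fallback makes the same C5–C6 bond by ionic chemistry and sets out from alcohol 9.
- Transacetalization with 3,4,5-trimethoxybenzaldehyde dimethyl acetal (PPTS) should give the mixed methyl acetal F1.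
- LiN(i-Pr)2 and Me3SiCl should convert it into the silyl ketene acetal F2.
- Me3SiOTf (cat.) at −78 °C should then ionize the acetal to the O7=C6 oxocarbenium ion, which the ketene acetal attacks through the tether (an intramolecular Mukaiyama-type addition), so the fusion is again cis.
- This comes back to the route at 16. Should its C6 epimer F3 form alongside, it is not separated but taken under the conditions of steps 9 and 10 through lactol F4 directly to 19.

**Step 11.** The equilibrium may stop well short of complete conversion because the exo preference is small, and the benzylic cation may be lost to intermolecular arylation or ring opening. The fallback replaces thermodynamic control by reagent control and sets out from 18.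
- DDQ in wet CH2Cl2 should abstract hydride only at C6, the sole electron-rich benzylic ether, and after capture of water give the ring-opened hydroxy ketone F5 (kept neutral to spare C5).
- Corey–Bakshi–Shibata reduction (BH3·SMe2, S-configured oxazaborolidine) should give the R carbinol, diol F6.
- Mitsunobu cyclodehydration (PPh3, DIAD) activates the primary C8 hydroxyl, and the C6 hydroxyl closes ring B with retention. This comes back to the route at 19.

**Step 4.** The lactone may be over-reduced, or the lactone acyl group may migrate to the freed primary alkoxide in the basic medium. The fallback sets out from 8.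
- LiOH/H2O2 in THF/H2O at 0 °C should cleave the auxiliary to the carboxylic acid F7; only the γ-lactone can re-form on acidification.
- BH3·SMe2 then reduces the acid selectively in the presence of the lactone. This comes back to the route at 9.

**Step 10.** The Lewis acid may ionize C6–O7 as well, with hydride capture of the benzylic cation (opening of ring B) or early scrambling. The fallback avoids the oxocarbenium ion, sets out from 16 and bypasses 17.
- LiBH4 in THF should reduce the lactone to diol F8.
- Mitsunobu cyclodehydration (PPh3, DIAD) activates the primary C4 hydroxyl, and the benzylic C2 hydroxyl closes ring A with retention. This comes back to the route at 18.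

## Further compounds

F1 | step 8 | 4-[(2R,3S)-3-({[methoxy(3,4,5-trimethoxyphenyl)methyl]oxy}methyl)-5-oxooxolan-2-yl]-2,6-dimethoxyphenyl 4-methylbenzenesulfonate (acetal carbon unassigned) | COC(OC[C@@H]1CC(=O)O[C@H]1c1cc(OC)c(OS(=O)(=O)c2ccc(C)cc2)c(OC)c1)c1cc(OC)c(OC)c(OC)c1
F2 | step 8 | trimethylsilyl ketene acetal of F1 | COC(OC[C@@H]1C=C(O[Si](C)(C)C)O[C@H]1c1cc(OC)c(OS(=O)(=O)c2ccc(C)cc2)c(OC)c1)c1cc(OC)c(OC)c(OC)c1
F3 | step 8 | 4-[(1S,2R,5R,6R)-4-oxo-6-(3,4,5-trimethoxyphenyl)-3,7-dioxabicyclo[3.3.0]octan-2-yl]-2,6-dimethoxyphenyl 4-methylbenzenesulfonate (C6 epimer of 16) | COc1cc([C@@H]2OC(=O)[C@@H]3[C@H]2CO[C@H]3c2cc(OC)c(OC)c(OC)c2)cc(OC)c1OS(=O)(=O)c1ccc(C)cc1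
F4 | step 8 | 4-[(1S,2R,5R,6R)-4-hydroxy-6-(3,4,5-trimethoxyphenyl)-3,7-dioxabicyclo[3.3.0]octan-2-yl]-2,6-dimethoxyphenyl 4-methylbenzenesulfonate (lactol of F3; C4 epimers) | COc1cc([C@@H]2OC(O)[C@@H]3[C@H]2CO[C@H]3c2cc(OC)c(OC)c(OC)c2)cc(OC)c1OS(=O)(=O)c1ccc(C)cc1
F5 | step 11 | 4-[(2R,3S,4S)-3-(hydroxymethyl)-4-(3,4,5-trimethoxybenzoyl)oxolan-2-yl]-2,6-dimethoxyphenyl 4-methylbenzenesulfonate | COc1cc([C@@H]2OC[C@@H](C(=O)c3cc(OC)c(OC)c(OC)c3)[C@H]2CO)cc(OC)c1OS(=O)(=O)c1ccc(C)cc1
F6 | step 11 | 4-[(2R,3S,4S)-3-(hydroxymethyl)-4-[(R)-hydroxy(3,4,5-trimethoxyphenyl)methyl]oxolan-2-yl]-2,6-dimethoxyphenyl 4-methylbenzenesulfonate | COc1cc([C@@H]2OC[C@@H]([C@@H](O)c3cc(OC)c(OC)c(OC)c3)[C@H]2CO)cc(OC)c1OS(=O)(=O)c1ccc(C)cc1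
F7 | step 4 | (2R,3R)-2-[3,5-dimethoxy-4-(tosyloxy)phenyl]-5-oxooxolane-3-carboxylic acid | OC(=O)[C@@H]1CC(=O)O[C@H]1c1cc(OC)c(OS(=O)(=O)c2ccc(C)cc2)c(OC)c1
F8 | step 10 | 4-{(R)-hydroxy[(3S,4S,5S)-4-(hydroxymethyl)-5-(3,4,5-trimethoxyphenyl)oxolan-3-yl]methyl}-2,6-dimethoxyphenyl 4-methylbenzenesulfonate | COc1cc([C@H](O)[C@@H]2CO[C@H](c3cc(OC)c(OC)c(OC)c3)[C@@H]2CO)cc(OC)c1OS(=O)(=O)c1ccc(C)cc1
A1 | alternative 1 | 3-{hydroxy[3,5-dimethoxy-4-(methoxymethoxy)phenyl]methyl}-5-menthyloxy-4-[2-(3,4,5-trimethoxyphenyl)-1,3-dithian-2-yl]oxolan-2-one (trans adduct) | O=C1O[C@H](O[C@H]2C[C@@H](C)CC[C@@H]2C(C)C)[C@@H](C2(c3cc(OC)c(OC)c(OC)c3)SCCCS2)[C@@H]1[C@@H](O)c1cc(OC)c(OCOC)c(OC)c1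
A2 | alternative 1 | (5S)-5-menthyloxyfuran-2(5H)-one (menthyl group as in A1) | O=C1C=C[C@@H](O[C@H]2C[C@@H](C)CC[C@@H]2C(C)C)O1
A3 | alternative 1 | 2-(3,4,5-trimethoxyphenyl)-1,3-dithiane | COc1cc(C2SCCCS2)cc(OC)c1OC
A4 | alternative 1 | 3,5-dimethoxy-4-(methoxymethoxy)benzaldehyde | COCOc1c(OC)cc(C=O)cc1OC
A5 | alternative 2 | 2-[3,5-dimethoxy-4-(methoxymethoxy)phenyl]-6-(3,4,5-trimethoxyphenyl)-3,7-dioxabicyclo[3.3.0]octane-4,8-dione | COCOc1c(OC)cc(cc1OC)[C@@H]1OC(=O)[C@@H]2[C@H]1C(=O)O[C@H]2c1cc(OC)c(OC)c(OC)c1
A6 | alternative 2 | dimethyl 2-[3,5-dimethoxy-4-(methoxymethoxy)benzoyl]-3-(3,4,5-trimethoxybenzoyl)butanedioate (C1 and C5 labile) | COC(=O)C(C(=O)c1cc(OC)c(OCOC)c(OC)c1)C(C(=O)OC)C(=O)c1cc(OC)c(OC)c(OC)c1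
A7 | alternative 3 | O-tert-butyldimethylsilyl ether of 20 | COc1cc([C@@H]2OC[C@@H]3[C@H]2CO[C@H]3c2cc(OC)c(OC)c(OC)c2)cc(OC)c1O[Si](C)(C)C(C)(C)C
A8 | alternative 3 | (E)-cinnamyl ether of (S)-oxiranyl(3,4,5-trimethoxyphenyl)methanol, cinnamyl aryl = 4-(tert-butyldimethylsilyloxy)-3,5-dimethoxyphenyl (epoxide carbon unassigned) | COc1cc(/C=C/CO[C@@H](c2cc(OC)c(OC)c(OC)c2)C2CO2)cc(OC)c1O[Si](C)(C)C(C)(C)C
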